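**Plan**
- Retrosynthetic cuts, in order: both acetates; the C13–O stereocentre and C14=C15 (back to a 13E-allylic alcohol, then a C13 methyl ketone); C9–C11 (side chain as a Grignard reagent on a C9 ketone); the second C4 methyl; then C5–C10 together with C1–C2 (intramolecular Diels–Alder); last the acyclic chain at C8–C9, C4=C5 and C6–C7.
- Enabling feature: C5–C10 is the bond shared by ring A and ring B. Cutting it with C1–C2 turns ring A into the diene C2=C3(OSi)–C4(CH3)=C5 and the dienophile C1=C10(CH3), joined by C6–C9, the future ring B.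
- The C3 oxygen becomes the 2-silyloxy donor of the diene; C8(=CH2)–C9(=O) is a cross-conjugated activating carbonyl. The C9 ketone is a helper and is removed in steps 7–8.
- Forward: the linear C13 trienol is assembled from four small pieces; oxidation triggers the cycloaddition that forms rings A and B at once; then the side chain, the C4 methyl, C3–OH, C13–C15 and the acetates follow.
- Stereochemistry: C5/C10 from the cycloaddition (trans from the transition state, absolute sense from a chiral oxazaborolidinium ion); C9 from face-selective hydride transfer; C3 (axial 3α-O) from LiBH(sec-Bu)3; C13 from Sharpless epoxidation with L-(+)-tartrate.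

Key step: step 6

Remark: locants C1–C20 are labdane locants (C3 ring acetate, C4 gem-dimethyl, C5/C10 ring fusion, C8 exocyclic methylene, C9 side chain, C13 tertiary acetate).
Assumption: the oxazaborolidinium enantiomer that gives the (4aS,8aS) adduct 12 can be chosen from the sense shown in the first run.
Assumption: ylide 5 and bromide 13 are purchased.

Step 1
Reactants: 1 allylmagnesium bromide; 2 2,3-dibromopropene
Product: 3 2-bromohexa-1,5-diene
Conditions: Et2O, 0 °C to rt
Reagents that add atoms: none
Why: Allylic substitution of the allylic bromide of 2 by the allyl Grignard reagent (SN2 and SN2′ give the same product) should leave the vinyl bromide untouched.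

Step 2
Reactants: 3 2-bromohexa-1,5-diene
Product: 4 4-bromopent-4-enal
Conditions: OsO4 (2 mol%), NaIO4, 2,6-lutidine, dioxane/H2O, rt
Reagents that add atoms: osmium tetroxide (catalytic oxygen carrier), O=[Os](=O)(=O)=O; sodium periodate, [Na+].[O-]I(=O)(=O)=O
Why: Lemieux–Johnson cleavage should take the electron-rich monosubstituted alkene much faster than the electron-poor 2-bromoalkene.

Step 3
Reactants: 4 4-bromopent-4-enal; 5 3-(triphenylphosphoranylidene)butan-2-one
Product: 6 (3E)-7-bromo-3-methylocta-3,7-dien-2-one
Conditions: CH2Cl2, 40 °C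
Reagents that add atoms: none
Why: Wittig olefination with a stabilised ylide should give the E-trisubstituted enone (acyl trans to the chain).

Step 4
Reactants: 6 (3E)-7-bromo-3-methylocta-3,7-dien-2-one
Product: 7 {[(3E)-7-bromo-3-methylocta-1,3,7-trien-2-yl]oxy}(tert-butyl)dimethylsilane
Conditions: TBSOTf, Et3N, CH2Cl2, −78 to 0 °C
Reagents that add atoms: tert-butyldimethylsilyl triflate, CC(C)(C)[Si](C)(C)OS(=O)(=O)C(F)(F)F
Why: Soft enolisation of the methyl ketone at its only α′-position should give the cross-conjugated 2-silyloxydiene with the E-alkene unchanged.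

Step 5
Reactants: 7 {[(3E)-7-bromo-3-methylocta-1,3,7-trien-2-yl]oxy}(tert-butyl)dimethylsilane; 8 methacrolein (2-methylprop-2-enal)
Product: 10 (7E)-9-[(tert-butyldimethylsilyl)oxy]-2,8-dimethyl-4-methylidenedeca-1,7,9-trien-3-ol (racemic carbinol), via vinyllithium 9 (not isolated)
Conditions: t-BuLi (2 equiv), Et2O, −78 °C; then 8, −78 °C; aq. NH4Cl
Reagents that add atoms: none
Why: Bromine–lithium exchange and 1,2-addition of the alkenyllithium to the enal should give the divinyl carbinol; its stereocentre is erased in step 6.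

Step 6
Reactants: 10 (7E)-9-[(tert-butyldimethylsilyl)oxy]-2,8-dimethyl-4-methylidenedeca-1,7,9-trien-3-ol
Product: 12 (4aS,8aS)-6-[(tert-butyldimethylsilyl)oxy]-5,8a-dimethyl-2-methylidene-3,4,4a,7,8,8a-hexahydronaphthalen-1(2H)-one (trans-fused; C9 ketone, C8 methylene, 5α-H, 10β-CH3, C3 silyl enol ether), via cross-conjugated dienone 11 (not isolated)
Conditions: MnO2 (excess), CH2Cl2, −10 °C, cold filtration; then 3,3-diphenyl-1-(2-methylphenyl)tetrahydro-1H,3H-pyrrolo[1,2-c][1,3,2]oxazaborole, C24H24BNO (24 mol%, enantiomer giving the 4aS,8aS adduct), HN(SO2CF3)2 (20 mol%), CH2Cl2, −78 to −40 °C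
Reagents that add atoms: none
Why: Proposed new method: MnO2 oxidises the bis-allylic carbinol to dienone 11, whose C9 carbonyl, bound to the chiral boron Lewis acid, lowers the LUMO of the C1=C10 isopropenyl unit so that the tethered 2-silyloxydiene C2=C3–C4=C5 adds across it in an asynchronous normal-demand intramolecular Diels–Alder reaction (C1–C2 leading, C5–C10 following); the closest known reaction types are the oxidation–cycloaddition cascade of 1,7,9-decatrien-3-ones and the oxazaborolidinium-catalysed enantioselective Diels–Alder reaction of acyclic enones with 2-silyloxydienes, neither shown for a cross-conjugated α,α′-disubstituted dienone in the intramolecular mode. Ring A closes as the cyclohexene of the [4+2] event (bonds C1–C2 and C5–C10) and ring B as the six-membered ring of the four-atom tether C6–C9, completed by the same C5–C10 bond (a 1,7,9-decatriene closing to a bicyclo[4.4.0]decene). The quaternary centre C10 and the adjacent C5 arise together: the trans relation of 10-CH3 and 5-H follows from the tether-exo, methyl-endo transition state with a chair-like tether, and the absolute configuration from the catalyst, whose aryl group is expected to shield one face of the bound enone. The step needs trans fusion, enantiofacial control and reaction at C1=C10 instead of C8=C17; the α-methyl group of the dienophile and the substituted diene interior (C3–OSi, C4–CH3) disfavour placing the bulky catalyst-bound acyl group under the diene, C8=C17 cannot reach the diene through a ring of workable size, and the low temperature suppresses the racemic background reaction and Nazarov closure. The silyl enol ether left at C3=C4 is the regiodefined enolate precursor for the C4 methylation in step 9.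

Step 7
Reactants: 12 (4aS,8aS)-silyloxy enone; 13 2-(2-bromoethyl)-2-methyl-1,3-dioxolane
Product: 16 (1S,4aS,8aS)-6-[(tert-butyldimethylsilyl)oxy]-5,8a-dimethyl-2-methylidene-1-[2-(2-methyl-1,3-dioxolan-2-yl)ethyl]-1,2,3,4,4a,7,8,8a-octahydronaphthalen-1-yl methyl carbonate (9β-carbonate), via Grignard reagent 14 (not isolated), via bromomagnesium alkoxide 15 (not isolated)
Conditions: 13, Mg, THF, 25 °C; CeCl3 (anhydrous), THF, −78 °C, then 12; then ClCO2Me, −78 °C to rt
Reagents that add atoms: methyl chloroformate, COC(=O)Cl
Why: Organocerium 1,2-addition to the non-enolisable enone (C10 quaternary, C8 sp2) should occur anti to the axial 10-methyl group, and the alkoxide is acylated in the same flask; the configuration of this carbinol is of no consequence because C9 is planarised in step 8.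

Step 8
Reactants: 16 9β-methyl carbonate
Product: 17 tert-butyl(dimethyl)silyl enol ether of 13,13-(ethylenedioxy)-4-methyl-trinorlabd-8(17)-en-3-one (C3=C4 enol ether, 9α-H, side chain 9β; 5R,9S,10R)
Conditions: Pd(OAc)2 (5 mol%), n-Bu3P (20 mol%), HCO2H, Et3N, THF, 40 °C
Reagents that add atoms: none
Why: Tsuji–Trost ionisation followed by formate hydrogenolysis should transfer hydride to the more substituted allyl terminus C9 from the α-face (anti to the 10-methyl group; the allyl complex can change faces through its CH2 terminus), giving the exocyclic C8=C17 alkene and the equatorial 9β side chain.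

Step 9
Reactants: 17 silyl enol ether
Product: 19 13,13-(ethylenedioxy)-14,15-dinorlabd-8(17)-en-3-one (5R,9S,10R), via lithium enolate 18 (not isolated)
Conditions: MeLi, THF/DMPU, 0 °C to rt; then MeI, −20 °C to rt
Reagents that add atoms: iodomethane, CI
Why: Si–O cleavage of the silyl enol ether gives the regiodefined C3–C4 enolate, whose C-methylation completes the C4 gem-dimethyl group without a new stereocentre (the enolate of the classical reductive methylation of 4-methyl-octalones).

Step 10
Reactants: 19 4,4-dimethyl-3-ketone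
Product: 21 3α-hydroxy-14,15-dinorlabd-8(17)-en-13-one (3R,5R,9S,10R), via ketal alcohol 20 (not isolated)
Conditions: LiBH(sec-Bu)3, THF, −78 °C; NaOH, H2O2, 0 °C; then pyridinium p-toluenesulfonate, acetone/H2O, 50 °C
Reagents that add atoms: water, O
Why: The bulky hydride should attack the C3 ketone along the equatorial trajectory (axial attack is blocked by the 1α and 5α hydrogens), giving the axial 3α-alcohol; mild acid then unmasks the C13 methyl ketone.

Step 11
Reactants: 21 3α-hydroxy methyl ketone; 22 triethyl phosphonoacetate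
Product: 24 ethyl (13E)-3α-hydroxylabda-8(17),13-dien-15-oate, via sodium phosphonate anion 23 (not isolated)
Conditions: NaH (3 equiv), 22 (2.5 equiv), THF, 0 to 60 °C
Reagents that add atoms: none
Why: Horner–Wadsworth–Emmons olefination of the methyl ketone should favour the E-enoate (ester trans to the larger CH2 substituent); the minor Z-isomer is removed by chromatography.

Step 12
Reactants: 24 E-enoate
Product: 25 (13E)-labda-8(17),13-diene-3α,15-diol
Conditions: (i-Bu)2AlH (3.5 equiv), CH2Cl2, −78 °C; Rochelle salt
Reagents that add atoms: none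
Why: 1,2-Reduction of the enoate should give the allylic alcohol with the alkene geometry unchanged.

Step 13
Reactants: 25 E-allylic alcohol
Product: 26 (13S,14S)-13,14-epoxylabd-8(17)-ene-3α,15-diol
Conditions: Ti(OiPr)4 (10 mol%), L-(+)-diethyl tartrate (12 mol%), t-BuOOH, 4 Å molecular sieves, CH2Cl2, −20 °C
Reagents that add atoms: tert-butyl hydroperoxide, CC(C)(C)OO
Why: Sharpless asymmetric epoxidation is reagent-controlled; L-(+)-tartrate on an (E)-3-methylalk-2-en-1-ol gives the (2S,3S) epoxide, here (13S,14S), and leaves the remote C3–OH and the exocyclic alkene untouched.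

Step 14
Reactants: 26 (13S,14S)-epoxy alcohol
Product: 28 (13S)-labda-8(17),14-diene-3α,13-diol, via epoxy iodide 27 (not isolated)
Conditions: PPh3 (1.2 equiv), I2 (1.2 equiv), imidazole, THF/MeCN, 0 °C; then Zn dust, AcOH, 0 °C to rt
Reagents that add atoms: none
Why: Appel iodination should select the primary alcohol over the hindered axial 3α-alcohol, and zinc-induced reductive β-elimination opens the epoxide with the C13–O bond retained, giving the (13S) tertiary vinyl carbinol.

Step 15
Reactants: 28 (13S)-3α,13-diol
Product: 29 (13S)-labda-8(17),14-diene-3α,13-diyl diacetate (3R,5R,9S,10R,13S; target)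
Conditions: Ac2O, DMAP, Et3N, CH2Cl2, rt to 40 °C
Reagents that add atoms: acetic anhydride, CC(=O)OC(C)=O
Why: DMAP-catalysed acylation under basic, non-ionising conditions should acetylate both the hindered secondary and the tertiary allylic alcohol without allylic transposition.

**Compound list**
1 | allylmagnesium bromide | C=CC[Mg]Br | starting material
2 | 2,3-dibromopropene | C=C(Br)CBr | starting material
3 | 2-bromohexa-1,5-diene | C=CCCC(Br)=C | intermediate
4 | 4-bromopent-4-enal | O=CCCC(Br)=C | intermediate
5 | 3-(triphenylphosphoranylidene)butan-2-one | CC(=O)C(C)=P(c1ccccc1)(c1ccccc1)c1ccccc1 | starting material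
6 | (3E)-7-bromo-3-methylocta-3,7-dien-2-one | CC(=O)/C(C)=C/CCC(Br)=C | intermediate
7 | {[(3E)-7-bromo-3-methylocta-1,3,7-trien-2-yl]oxy}(tert-butyl)dimethylsilane | C=C(O[Si](C)(C)C(C)(C)C)/C(C)=C/CCC(Br)=C | intermediate
8 | methacrolein | C=C(C)C=O | starting material
9 | 7-lithio analogue of 7 (vinyllithium) | C=C(O[Si](C)(C)C(C)(C)C)/C(C)=C/CCC([Li])=C | intermediate (not isolated)
10 | (7E)-9-[(tert-butyldimethylsilyl)oxy]-2,8-dimethyl-4-methylidenedeca-1,7,9-trien-3-ol (racemic) | C=C(C)C(O)C(=C)CC/C=C(C)/C(O[Si](C)(C)C(C)(C)C)=C | intermediate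
11 | (7E)-9-[(tert-butyldimethylsilyl)oxy]-2,8-dimethyl-4-methylidenedeca-1,7,9-trien-3-one | C=C(C)C(=O)C(=C)CC/C=C(C)/C(O[Si](C)(C)C(C)(C)C)=C | intermediate (not isolated)
12 | (4aS,8aS)-6-[(tert-butyldimethylsilyl)oxy]-5,8a-dimethyl-2-methylidene-3,4,4a,7,8,8a-hexahydronaphthalen-1(2H)-one | O=C1C(=C)CC[C@H]2C(C)=C(O[Si](C)(C)C(C)(C)C)CC[C@]12C | intermediate
13 | 2-(2-bromoethyl)-2-methyl-1,3-dioxolane | CC1(CCBr)OCCO1 | starting material
14 | [2-(2-methyl-1,3-dioxolan-2-yl)ethyl]magnesium bromide | CC1(CC[Mg]Br)OCCO1 | intermediate (not isolated)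
15 | bromomagnesium alkoxide of the 9β-carbinol | CC1(CC[C@]2(O[Mg]Br)C(=C)CC[C@H]3C(C)=C(O[Si](C)(C)C(C)(C)C)CC[C@]23C)OCCO1 | intermediate (not isolated)
16 | (1S,4aS,8aS)-6-[(tert-butyldimethylsilyl)oxy]-5,8a-dimethyl-2-methylidene-1-[2-(2-methyl-1,3-dioxolan-2-yl)ethyl]-1,2,3,4,4a,7,8,8a-octahydronaphthalen-1-yl methyl carbonate | CC1(CC[C@]2(OC(=O)OC)C(=C)CC[C@H]3C(C)=C(O[Si](C)(C)C(C)(C)C)CC[C@]23C)OCCO1 | intermediate
17 | (5R,9S,10R) C3 tert-butyldimethylsilyl enol ether with C8 methylene, 9α-H and the 9β dioxolanyl-ethyl side chain | CC1(CC[C@H]2C(=C)CC[C@H]3C(C)=C(O[Si](C)(C)C(C)(C)C)CC[C@]23C)OCCO1 | intermediate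
18 | lithium C3–C4 enolate of 17 | CC1(CC[C@H]2C(=C)CC[C@H]3C(C)=C(O[Li])CC[C@]23C)OCCO1 | intermediate (not isolated)
19 | (5R,9S,10R)-13,13-(ethylenedioxy)-14,15-dinorlabd-8(17)-en-3-one | CC1(CC[C@H]2C(=C)CC[C@H]3C(C)(C)C(=O)CC[C@]23C)OCCO1 | intermediate
20 | (3R,5R,9S,10R)-13,13-(ethylenedioxy)-14,15-dinorlabd-8(17)-en-3α-ol | CC1(CC[C@H]2C(=C)CC[C@H]3C(C)(C)[C@H](O)CC[C@]23C)OCCO1 | intermediate (not isolated)
21 | (3R,5R,9S,10R)-3α-hydroxy-14,15-dinorlabd-8(17)-en-13-one | CC(=O)CC[C@H]1C(=C)CC[C@H]2C(C)(C)[C@H](O)CC[C@]12C | intermediate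
22 | triethyl phosphonoacetate | CCOC(=O)CP(=O)(OCC)OCC | starting material
23 | sodium salt of triethyl phosphonoacetate | [Na+].CCOC(=O)[CH-]P(=O)(OCC)OCC | intermediate (not isolated)
24 | ethyl (13E)-3α-hydroxylabda-8(17),13-dien-15-oate | CCOC(=O)/C=C(\C)CC[C@H]1C(=C)CC[C@H]2C(C)(C)[C@H](O)CC[C@]12C | intermediate
25 | (13E)-labda-8(17),13-diene-3α,15-diol | OC/C=C(\C)CC[C@H]1C(=C)CC[C@H]2C(C)(C)[C@H](O)CC[C@]12C | intermediate
26 | (13S,14S)-13,14-epoxylabd-8(17)-ene-3α,15-diol | OC[C@@H]1O[C@@]1(C)CC[C@H]2C(=C)CC[C@H]3C(C)(C)[C@H](O)CC[C@]23C | intermediate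
27 | (13S,14R)-13,14-epoxy-15-iodolabd-8(17)-en-3α-ol | IC[C@@H]1O[C@@]1(C)CC[C@H]2C(=C)CC[C@H]3C(C)(C)[C@H](O)CC[C@]23C | intermediate (not isolated)
28 | (13S)-labda-8(17),14-diene-3α,13-diol | C=C[C@](C)(CC[C@H]1C(=C)CC[C@H]2C(C)(C)[C@H](O)CC[C@]12C)O | intermediate
29 | (13S)-labda-8(17),14-diene-3α,13-diyl diacetate | C=C[C@](C)(CC[C@H]1C(=C)CC[C@H]2C(C)(C)[C@H](OC(C)=O)CC[C@]12C)OC(C)=O | target

**Totals**
Total step count: 15. Longest linear sequence: 15 steps (1 and 2 to 29); 5, 8, 13 and 22 enter as purchased building blocks.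

**Steps most likely to fail**

Step 6 (proposed method). What may go wrong: poor enantiofacial discrimination, for example because the uncatalysed cycloaddition of 11 competes with the catalysed one, or Nazarov closure of the acid-bound dienone. Fallback: from 10 the cascade is run without catalyst (MnO2, CH2Cl2, 0 °C to rt), which should give racemic 12, that is 12 together with its enantiomer, the (4aR,8aR)-silyloxy enone F1. The two are separated by preparative chromatography on a chiral stationary phase (amylose tris(3,5-dimethylphenylcarbamate), supercritical CO2/2-propanol), and the (4aS,8aS) enantiomer returns to the route as 12.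

Step 8. What may go wrong: hydride transfer to the primary terminus C17 (giving the tetrasubstituted C8=C9 alkene) or diene formation by β-hydride elimination from the allyl complex. Fallback: from 16, zerovalent-palladium-catalysed allylic substitution (Pd2(dba)3, PPh3, THF, rt) with N′-isopropylidene-2-nitrobenzenesulfonohydrazide should give the N-allyl sulfonyl hydrazone F2 at the primary terminus C17. Mild hydrolysis (trifluoroethanol/H2O, rt) releases the allylic diazene F3, which loses N2 by retro-ene hydrogen transfer to C9 and returns to the route at 17.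

Step 9. What may go wrong: sluggish Si–O cleavage of the hindered silyl enol ether by MeLi, with proton transfer or O-methylation competing with C-methylation. Fallback: from 17, Saegusa–Ito oxidation (Pd(OAc)2, MeCN, rt) should give the 4-methyl-Δ4-3-ketone F4. Dissolving-metal reduction (Li, liquid NH3/THF, −78 °C) regenerates lithium enolate 18 with the trans (5α-H) fusion, and MeI returns the route to 19. This path also resets C5, so it would correct any cis-fused material carried on from step 6.

**Further compounds**
F1 | step 6 | (4aR,8aR)-6-[(tert-butyldimethylsilyl)oxy]-5,8a-dimethyl-2-methylidene-3,4,4a,7,8,8a-hexahydronaphthalen-1(2H)-one (enantiomer of 12) | O=C1C(=C)CC[C@@H]2C(C)=C(O[Si](C)(C)C(C)(C)C)CC[C@@]12C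
F2 | step 8 | N-allyl N-(2-nitrobenzenesulfonyl) acetone hydrazone at C17 of the C8=C9 olefin | CC1(CCC2=C(CN(N=C(C)C)S(=O)(=O)c3ccccc3[N+](=O)[O-])CC[C@H]3C(C)=C(O[Si](C)(C)C(C)(C)C)CC[C@]23C)OCCO1
F3 | step 8 | C17 allylic diazene of the C8=C9 olefin | CC1(CCC2=C(CN=N)CC[C@H]3C(C)=C(O[Si](C)(C)C(C)(C)C)CC[C@]23C)OCCO1
F4 | step 9 | (9S,10R) 4-methyl-Δ4-3-ketone with C8 methylene and the dioxolanyl-ethyl side chain | CC1(CC[C@H]2C(=C)CCC3=C(C)C(=O)CC[C@]23C)OCCO1
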